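Atom labels run along the target SMILES from the CH that bears CO2Me: C1, C2, C3 (quaternary), C4 (lactam C=O), N5, C6, C7, C8, C9, C10=C11, C12, C13, C14, C15 (quaternary), C16 (CH2OAc), C17, C18, C19 (CHOH), C20 (its methyl is C21), C22. Ring A is C1-C2-C3-C11-C12, ring B is C10-C11-C12-C13-C14, ring C is the cycloheptene C3-C11-C10-C9-C8-C7-C15, ring D is the lactam C3-C4-N5-C6-C7-C15, and ring E is the nine-membered ring through N5, C22, C20, C19, C18, C17 and C15.
Enabling feature: N5 of ring D is tied through C22 and C20 to the carbinol C19, so ring D is a lactam whose nitrogen carries a 3-hydroxyalkyl chain. A 1,3-azido alcohol leaves exactly this unit when its nitrogen is inserted between C4 and C6 of the cyclopentanone C3-C4-C6-C7-C15.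
Cuts, last made first: H–C1/H–C12 and the C17–C18 π bond (hydrogenation), C17=C18 (ring-closing metathesis), C4–N5 and N5–C6 (azido-Schmidt insertion), C7–C8 (radical conjugate addition), C1=C12 (Horner–Wadsworth–Emmons), C10–C14 (Nazarov), C11–C12–C13 (carbonylative Stille), C2–C3 (Michael), C3–C11 (acylation), C15–C17 (conjugate addition).
Forward ring order: the five-membered ketone ring is present from the start. Then come ring B, ring A and ring C, then ring D by enlargement of the ketone ring with attachment of the C18–C22 arm, and finally ring E.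
Stereochemistry: C15 comes from a copper-catalysed enantioselective vinyl conjugate addition. C3 follows from C15 (the Michael acceptor enters opposite the silyloxymethyl arm) and C7 from the tether in the ring C closure. C19 and C20 come from an Evans syn aldol, and C1 and C12 from syn hydrogenation on the face away from C15.

Key step: step 21

Remark: the ketone enters the key step at the dienoate oxidation level (C1=C12–C11=C10). This spares the C15 vinyl group an early hydrogenation and makes C3 a poorer migrating group.
Remark: 12 is drawn as the diketone, and C3 is stereolabile there until step 8. C1 of 14–18 is a mixture of epimers that vanishes in step 12.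
Remark: the ring E alkene of 33 is assumed to be Z, and either geometry is consumed in step 23. Azide 29 is of low molecular weight and is handled only in solution.

Step 1
Reactants: 1 cyclopentane-1,3-dione
Product: 2 3-bromocyclopent-2-en-1-one
Conditions: PBr3 (0.4 equiv), ClCH2CH2Cl, reflux
Reagents that add atoms: phosphorus tribromide, BrP(Br)Br
Why: The dione reacts through its enol as a vinylogous acid, so PBr3 exchanges OH for Br and gives the β-bromoenone (vinylogous acid bromide formation).

Step 2
Reactants: 2 3-bromocyclopent-2-en-1-one; 3 (tributylstannyl)methanol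
Product: 4 3-(hydroxymethyl)cyclopent-2-en-1-one
Conditions: Pd(PPh3)4 (5 mol %), dioxane, 90 °C
Reagents that add atoms: none
Why: Stille coupling of the activated vinyl bromide transfers the hydroxymethyl group (C16) from tin faster than butyl and leaves the enone intact.

Step 3
Reactants: 4 3-(hydroxymethyl)cyclopent-2-en-1-one
Product: 5 3-[(tert-butyldiphenylsilyloxy)methyl]cyclopent-2-en-1-one
Conditions: t-BuPh2SiCl, imidazole, CH2Cl2, rt
Reagents that add atoms: tert-butyl(chloro)diphenylsilane, CC(C)(C)[Si](Cl)(c1ccccc1)c1ccccc1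
Why: Standard silylation of the primary alcohol installs a bulky, acid-tolerant group that later shields one face of C3.

Step 4
Reactants: 5 3-[(tert-butyldiphenylsilyloxy)methyl]cyclopent-2-en-1-one; 6 ethynyltrimethylsilane
Product: 8 (S)-3-[(tert-butyldiphenylsilyloxy)methyl]-3-[1-(trimethylsilyl)vinyl]cyclopentan-1-one, via diisobutyl[1-(trimethylsilyl)vinyl]alane 7 (not isolated)
Conditions: 6, i-Bu2AlH, hexane/THF, 55 °C; then 5, Cu(OTf)2 (5 mol %), chiral sulfonate-bearing N-heterocyclic carbene ligand (5 mol %), THF, 0 °C to rt; aq potassium sodium tartrate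
Reagents that add atoms: none
Why: Hydroalumination puts aluminium on the silicon-bearing alkyne carbon, and the copper-catalysed enantioselective conjugate addition of this vinylalane to the β-substituted enone creates quaternary C15, the ligand enantiomer being chosen so that the S ketone results.

Step 5
Reactants: 8 (S)-3-[(tert-butyldiphenylsilyloxy)methyl]-3-[1-(trimethylsilyl)vinyl]cyclopentan-1-one
Product: 9 (R)-3-[(tert-butyldiphenylsilyloxy)methyl]-3-vinylcyclopentan-1-one
Conditions: CF3CO2H, CH2Cl2, 0 °C to rt
Reagents that add atoms: none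
Why: Protodesilylation of the vinylsilane by ipso protonation frees the plain vinyl group (C17) without touching C15 or the robust silyl ether.

Step 6
Reactants: 9 (R)-3-[(tert-butyldiphenylsilyloxy)methyl]-3-vinylcyclopentan-1-one
Product: 10 (R)-4-[(tert-butyldiphenylsilyloxy)methyl]-4-vinylcyclopent-2-en-1-one
Conditions: 2-iodoxybenzoic acid (IBX, 2 equiv), DMSO, 75 °C
Reagents that add atoms: none
Why: IBX dehydrogenation of the ketone can only introduce the C6=C7 double bond because C15 on the other side carries no hydrogen.

Step 7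
Reactants: 10 (R)-4-[(tert-butyldiphenylsilyloxy)methyl]-4-vinylcyclopent-2-en-1-one; 11 4-chlorobutanoyl chloride
Product: 12 (4R)-5-(4-chlorobutanoyl)-4-[(tert-butyldiphenylsilyloxy)methyl]-4-vinylcyclopent-2-en-1-one (1,3-diketone, C3 stereolabile)
Conditions: LiN(SiMe3)2 (2.2 equiv), toluene/THF, −78 to 0 °C; 11; dilute aq HCl
Reagents that add atoms: none
Why: C3 is the only enolisable position of enone 10, so its lithium enolate undergoes Claisen-type C-acylation by the acid chloride (C8–C11 unit) and the second equivalent of base stores the product as its diketonate.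

Step 8
Reactants: 12 the 1,3-diketone; 13 trimethyl 2-phosphonoacrylate
Product: 14 methyl 3-[(1S,5R)-1-(4-chlorobutanoyl)-5-[(tert-butyldiphenylsilyloxy)methyl]-2-oxo-5-vinylcyclopent-3-en-1-yl]-2-(dimethoxyphosphoryl)propanoate (C11 acyl group cis to CH2OSi, C2 chain cis to vinyl)
Conditions: Et3N (20 mol %), CH2Cl2, 0 °C to rt
Reagents that add atoms: none
Why: Amine-catalysed Michael addition of the soft diketone nucleophile to the doubly activated acrylate forms C2–C3, and the acceptor should approach the planar enolate from the vinyl side, opposite the bulky silyloxymethyl arm on C15, which puts the C11 acyl group cis to C16 and fixes C3.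

Step 9
Reactants: 14 the quaternary diketone phosphonate
Product: 15 (Z)-enol triflate of 14 (C11(OTf)=C10H–C9H2–C8H2Cl in place of the 4-chlorobutanoyl group)
Conditions: KN(SiMe3)2 (2.2 equiv), THF, −78 °C; N-(5-chloropyridin-2-yl)bis(trifluoromethanesulfonimide); AcOH, −78 °C
Reagents that add atoms: N-(5-chloropyridin-2-yl)bis(trifluoromethanesulfonimide), FC(F)(F)S(=O)(=O)N(c1ccc(Cl)cn1)S(=O)(=O)C(F)(F)F
Why: The phosphonoacetate C1–H is removed first and carried as its potassium salt, the second equivalent of base can then deprotonate only C10 because the enone carbonyl C4 has no α-hydrogen, and O-sulfonylation of the more reactive ketone enolate gives the enol triflate (enolate triflation).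

Step 10
Reactants: 15 the enol triflate; 16 tributyl(vinyl)stannane
Product: 17 cross-conjugated divinyl ketone (C11 of 15 now bears C12(=O)–C13H=C14H2 instead of OTf)
Conditions: Pd(PPh3)4 (10 mol %), LiCl (3 equiv), CO (1 atm), THF, 55 °C
Reagents that add atoms: carbon monoxide, [C-]#[O+]
Why: Carbonylative Stille coupling, in which zerovalent palladium inserts into the C11–O bond, CO inserts as C12 and tin delivers the vinyl group, gives the divinyl ketone under neutral conditions.

Step 11
Reactants: 17 the divinyl ketone
Product: 18 ring B cyclopentenone (C3 bears a 2-(2-chloroethyl)-5-oxocyclopent-1-en-1-yl group; C12 is the ketone)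
Conditions: MeSO3H (5 equiv), CH2Cl2, 0 °C to rt
Reagents that add atoms: none
Why: Acid-promoted Nazarov 4π-conrotatory electrocyclisation forms C10–C14, and loss of the C10 proton places the double bond in the more substituted C10=C11 position, so the alkene geometry of 17 is of no consequence.

Step 12
Reactants: 18 the ring B cyclopentenone
Product: 19 spiro tricyclic dienoate (3R,15R): rings A and B with C1(CO2Me)=C12–C11=C10, spiro at C3 to the cyclopentenone C3-C4(=O)-C6=C7-C15; C10 bears CH2CH2Cl
Conditions: NaH (1.1 equiv), THF, 0 °C to rt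
Reagents that add atoms: none
Why: Intramolecular Horner–Wadsworth–Emmons olefination of the C12 ketone by the most acidic site, the C1 phosphonoacetate, closes five-membered ring A (5-exo-trig attack on C=O) irreversibly and delivers the C1=C12 bond in the same operation.

Step 13
Reactants: 19 the chloro dienoate
Product: 20 the corresponding iodide (C8–I)
Conditions: NaI (5 equiv), acetone, reflux
Reagents that add atoms: sodium iodide, [Na+].[I-]
Why: Finkelstein exchange, driven by precipitation of NaCl, turns the inert chloride into the iodide needed for radical generation.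

Step 14
Reactants: 20 the iodide
Product: 21 tetracyclic ketone (3R,7R,15R): rings A, B, C and the cyclopentanone C3-C4-C6-C7-C15; C15 bears vinyl (over the ketone bridge) and CH2OSi-t-BuPh2 (over ring C)
Conditions: Bu3SnH (1.3 equiv, slow addition), AIBN (20 mol %), benzene (5 mM), 80 °C
Reagents that add atoms: none
Why: In this tin-hydride-mediated 7-exo-trig radical conjugate addition (Giese type) the C8 radical, held cis to C3 by the C10=C11 bond, can reach the enone only at C7 and only on the face that carries C11, which closes ring C and fixes C7.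

Step 15
Reactants: 21 the silyl-protected tetracyclic ketone
Product: 22 the C16 primary alcohol
Conditions: Bu4NF, AcOH (1:1), THF, rt
Reagents that add atoms: none
Why: Buffered fluoride cleaves the silyl ether while the acetic acid keeps the medium too weakly basic for oxa-Michael addition of the freed C16 alcohol to the dienoate.

Step 16
Reactants: 22 the C16 alcohol
Product: 23 tetracyclic C4 ketone acetate (3R,7R,15R) with C15 vinyl group and C1=C12–C11=C10 dienoate
Conditions: Ac2O, pyridine, DMAP (cat.), CH2Cl2, rt
Reagents that add atoms: acetic anhydride, CC(=O)OC(C)=O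
Why: Acylation of the only hydroxyl group installs the C16 acetate of the target.

Step 17
Reactants: 24 (S)-4-benzyl-3-propanoyloxazolidin-2-one; 25 acrolein
Product: 26 (S)-4-benzyl-3-[(2S,3R)-3-hydroxy-2-methylpent-4-enoyl]oxazolidin-2-one
Conditions: Bu2BOTf, Et3N, CH2Cl2, −78 to 0 °C; 25, −78 °C; H2O2, MeOH, pH 7 buffer
Reagents that add atoms: none
Why: In the Evans syn aldol the Z boron enolate reacts through a Zimmerman–Traxler chair on the face left open by the benzyl group, which sets C20 and C19 together in the syn relationship required.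

Step 18
Reactants: 26 the syn aldol
Product: 27 (2R,3R)-2-methylpent-4-ene-1,3-diol
Conditions: LiBH4, THF, 0 °C to rt
Reagents that add atoms: none
Why: Borohydride reduces the activated imide carbonyl to the primary alcohol (C22) and releases the auxiliary without enolising C20.

Step 19
Reactants: 27 the diol
Product: 28 (2R,3R)-3-hydroxy-2-methylpent-4-en-1-yl 4-methylbenzenesulfonate
Conditions: TsCl (1.05 equiv), Et3N, DMAP (cat.), CH2Cl2, 0 °C
Reagents that add atoms: 4-methylbenzenesulfonyl chloride, Cc1ccc(S(=O)(=O)Cl)cc1
Why: The unhindered primary hydroxyl is sulfonylated much faster than the branched secondary allylic one.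

Step 20
Reactants: 28 the primary tosylate
Product: 29 (3R,4R)-5-azido-4-methylpent-1-en-3-ol
Conditions: NaN3, DMF, 60 °C
Reagents that add atoms: sodium azide, [Na+].[N-]=[N+]=[N-]
Why: SN2 displacement at primary C22 introduces the azide without touching C19 or C20.

Step 21
Reactants: 23 tetracyclic C4 ketone acetate; 29 (3R,4R)-5-azido-4-methylpent-1-en-3-ol
Product: 32 ring D lactam (3R,7S,15R,19R,20R) bearing the N5 hydroxyalkenyl arm, via spiro aminodiazonium ion 30 (not isolated), via bicyclic iminium ether 31 (not isolated)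
Conditions: 29 (2 equiv), BF3·OEt2 (5 equiv), CH2Cl2, −78 °C to rt; then sat. aq NaHCO3, rt
Reagents that add atoms: water, O
Why: BF3 lets the C19 hydroxyl of 29 add to the C4 carbonyl, the hemiketal ionises to an oxocarbenium ion, the azide nitrogen bonded to C22 closes onto C4 (6-endo-trig) to give the spiro 1,3-oxazinane aminodiazonium ion 30, and the C4–C6 bond lying antiperiplanar to the N–N2 bond shifts to nitrogen as N2 leaves, giving iminium ether 31, which bicarbonate water opens at C4 to the lactam and the free C19 alcohol. The closest known reaction is the Lewis-acid-promoted Schmidt ring expansion of cyclic ketones with 1,3-hydroxyalkyl azides to N-(3-hydroxyalkyl) lactams. Ring D is therefore not closed by a ring-closing attack but arises by one-atom enlargement of the five-membered ketone ring through a 1,2-shift that forms C4–N5 and N5–C6 in one operation. No stereocentre is created: C3, C7 and C15 are untouched, the migrating C6 is a methylene, and C19 and C20 keep their configuration because water attacks C4 and not C19. The selectivity needed is migration of C6 instead of C3, and in the oxazinane chair the fully substituted C3 takes the equatorial site, which leaves C6 axial and anti to the axial diazonium group. In addition C3 is bonded to the electron-poor dienoate carbon C11 at this oxidation level, which lowers its migratory aptitude and disfavours the competing fragmentation to a C3 cation.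

Step 22
Reactants: 32 the ring D lactam diene
Product: 33 pentacyclic lactam with the C17=C18 (Z) double bond in ring E
Conditions: second-generation Hoveyda–Grubbs catalyst (15 mol %), 1,4-benzoquinone (30 mol %), toluene (1 mM), 90 °C
Reagents that add atoms: none
Why: In the ring-closing metathesis the catalyst loads on the less hindered allylic-alcohol alkene and then closes onto the neopentyl C15 vinyl group, which the rigid lactam holds over ring D close to N5, while high dilution and loss of ethene favour the nine-membered ring.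

Step 23
Reactants: 33 the pentacyclic triene
Product: 34 target CNP0296366.1 (1R,3R,7S,12R,15R,19R,20R)
Conditions: [Ir(cod)(PCy3)(py)]PF6 (20 mol %), H2 (60 bar), CH2Cl2, rt
Reagents that add atoms: none
Why: Homogeneous iridium-catalysed hydrogenation saturates the disubstituted C17=C18 bond first and then adds H2 syn to the ester-conjugated C1=C12 bond from the face opposite C15 and its CH2OAc arm, which sets C1 and C12 together, while the then isolated tetrasubstituted C10=C11 bond is too hindered to react.

Compound list
1 | cyclopentane-1,3-dione | O=C1CCC(=O)C1 | starting material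
2 | 3-bromocyclopent-2-en-1-one | O=C1C=C(Br)CC1 | intermediate
3 | (tributylstannyl)methanol | OC[Sn](CCCC)(CCCC)CCCC | starting material
4 | 3-(hydroxymethyl)cyclopent-2-en-1-one | O=C1C=C(CO)CC1 | intermediate
5 | 3-[(tert-butyldiphenylsilyloxy)methyl]cyclopent-2-en-1-one | O=C1C=C(CO[Si](c2ccccc2)(c2ccccc2)C(C)(C)C)CC1 | intermediate
6 | ethynyltrimethylsilane | C#C[Si](C)(C)C | starting material
7 | diisobutyl[1-(trimethylsilyl)vinyl]alane | C=C([Si](C)(C)C)[Al](CC(C)C)CC(C)C | intermediate
8 | (S)-3-[(tert-butyldiphenylsilyloxy)methyl]-3-[1-(trimethylsilyl)vinyl]cyclopentan-1-one | O=C1CC[C@](CO[Si](c2ccccc2)(c2ccccc2)C(C)(C)C)(C(=C)[Si](C)(C)C)C1 | intermediate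
9 | (R)-3-[(tert-butyldiphenylsilyloxy)methyl]-3-vinylcyclopentan-1-one | O=C1CC[C@](CO[Si](c2ccccc2)(c2ccccc2)C(C)(C)C)(C=C)C1 | intermediate
10 | (R)-4-[(tert-butyldiphenylsilyloxy)methyl]-4-vinylcyclopent-2-en-1-one | O=C1C=C[C@](CO[Si](c2ccccc2)(c2ccccc2)C(C)(C)C)(C=C)C1 | intermediate
11 | 4-chlorobutanoyl chloride | O=C(Cl)CCCCl | starting material
12 | (4R)-5-(4-chlorobutanoyl)-4-[(tert-butyldiphenylsilyloxy)methyl]-4-vinylcyclopent-2-en-1-one | O=C1C=C[C@](CO[Si](c2ccccc2)(c2ccccc2)C(C)(C)C)(C=C)C1C(=O)CCCCl | intermediate
13 | trimethyl 2-phosphonoacrylate | C=C(C(=O)OC)P(=O)(OC)OC | starting material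
14 | Michael adduct, (3S,15R), C1 epimers | COC(=O)C(P(=O)(OC)OC)C[C@]1(C(=O)CCCCl)C(=O)C=C[C@]1(CO[Si](c2ccccc2)(c2ccccc2)C(C)(C)C)C=C | intermediate
15 | (Z)-C11 enol triflate, (3S,15R) | COC(=O)C(P(=O)(OC)OC)C[C@]1(/C(OS(=O)(=O)C(F)(F)F)=C/CCCl)C(=O)C=C[C@]1(CO[Si](c2ccccc2)(c2ccccc2)C(C)(C)C)C=C | intermediate
16 | tributyl(vinyl)stannane | C=C[Sn](CCCC)(CCCC)CCCC | starting material
17 | divinyl ketone, (3S,15R) | COC(=O)C(P(=O)(OC)OC)C[C@]1(/C(C(=O)C=C)=C/CCCl)C(=O)C=C[C@]1(CO[Si](c2ccccc2)(c2ccccc2)C(C)(C)C)C=C | intermediate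
18 | ring B cyclopentenone, (3S,15R) | COC(=O)C(P(=O)(OC)OC)C[C@]1(C2=C(CCCl)CCC2=O)C(=O)C=C[C@]1(CO[Si](c3ccccc3)(c3ccccc3)C(C)(C)C)C=C | intermediate
19 | spiro tricyclic chloro dienoate, (3R,15R) | COC(=O)C1=C2CCC(CCCl)=C2[C@@]3(C1)C(=O)C=C[C@]3(CO[Si](c4ccccc4)(c4ccccc4)C(C)(C)C)C=C | intermediate
20 | spiro tricyclic iodo dienoate, (3R,15R) | COC(=O)C1=C2CCC(CCI)=C2[C@@]3(C1)C(=O)C=C[C@]3(CO[Si](c4ccccc4)(c4ccccc4)C(C)(C)C)C=C | intermediate
21 | tetracyclic ketone silyl ether, (3R,7R,15R) | COC(=O)C1=C2CCC3=C2[C@@]4(C1)C(=O)C[C@@H](CC3)[C@]4(CO[Si](c5ccccc5)(c5ccccc5)C(C)(C)C)C=C | intermediate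
22 | tetracyclic ketone C16 alcohol, (3R,7R,15R) | COC(=O)C1=C2CCC3=C2[C@@]4(C1)C(=O)C[C@@H](CC3)[C@]4(CO)C=C | intermediate
23 | tetracyclic C4 ketone acetate, (3R,7R,15R) | COC(=O)C1=C2CCC3=C2[C@@]4(C1)C(=O)C[C@@H](CC3)[C@]4(COC(C)=O)C=C | intermediate
24 | (S)-4-benzyl-3-propanoyloxazolidin-2-one | CCC(=O)N1[C@@H](Cc2ccccc2)COC1=O | starting material
25 | acrolein | C=CC=O | starting material
26 | (S)-4-benzyl-3-[(2S,3R)-3-hydroxy-2-methylpent-4-enoyl]oxazolidin-2-one | C=C[C@@H](O)[C@H](C)C(=O)N1[C@@H](Cc2ccccc2)COC1=O | intermediate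
27 | (2R,3R)-2-methylpent-4-ene-1,3-diol | C=C[C@@H](O)[C@H](C)CO | intermediate
28 | (2R,3R)-3-hydroxy-2-methylpent-4-en-1-yl 4-methylbenzenesulfonate | C=C[C@@H](O)[C@H](C)COS(=O)(=O)c1ccc(C)cc1 | intermediate
29 | (3R,4R)-5-azido-4-methylpent-1-en-3-ol | C=C[C@@H](O)[C@H](C)CN=[N+]=[N-] | intermediate
30 | spiro 1,3-oxazinane aminodiazonium ion (hydroxytrifluoroborate) | COC(=O)C1=C2CCC3=C2[C@@]4(C1)C5(C[C@@H](CC3)[C@]4(COC(C)=O)C=C)O[C@H](C=C)[C@H](C)CN5[N+]#N.O[B-](F)(F)F | intermediate
31 | bicyclic iminium ether (hydroxytrifluoroborate) | COC(=O)C1=C2CCC3=C2[C@@]4(C1)C5=[N+](C[C@@H](C)[C@@H](C=C)O5)C[C@@H](CC3)[C@]4(COC(C)=O)C=C.O[B-](F)(F)F | intermediate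
32 | ring D lactam with N5 arm and two terminal alkenes, (3R,7S,15R,19R,20R) | COC(=O)C1=C2CCC3=C2[C@@]4(C1)C(=O)N(C[C@@H](C)[C@H](O)C=C)C[C@@H](CC3)[C@]4(COC(C)=O)C=C | intermediate
33 | pentacyclic lactam with C17=C18 (Z) | COC(=O)C1=C2CCC3=C2[C@@]4(C1)C(=O)N5C[C@@H](CC3)[C@]4(COC(C)=O)/C=C\[C@@H](O)[C@H](C)C5 | intermediate
34 | CNP0296366.1 | COC(=O)[C@@H]1C[C@@]23C(=O)N4C[C@@H](CCC5=C2[C@@H]1CC5)[C@]3(COC(C)=O)CC[C@@H](O)[C@H](C)C4 | target

Total step count: 23. Longest linear sequence: 19 steps (steps 1–16, then 21–23).

Steps most likely to fail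

Step 21. Hemiketal formation at the neopentyl C4 carbonyl may be too slow, or C3 may migrate or fragment instead of C6 shifting.
- The fallback sets out from 23 and builds the same C4–N5 and N5–C6 bonds by cleavage and re-closure.
- Me3SiOTf/Et3N converts the ketone into the trimethylsilyl enol ether F1.
- Rubottom oxidation with buffered mCPBA, which takes the electron-rich enol ether before the electron-poor dienoate or the vinyl group, gives the C6 α-hydroxy ketone F2.
- Pb(OAc)4 in methanol cleaves C4–C6 to the C4 methyl ester C6 aldehyde F3.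
- Staudinger reduction of 29 (PPh3, wet THF) gives the amino alcohol F4.
- Reductive amination with NaBH(OAc)3 joins N5 to C6 in the amino ester F5.
- Heating with 2-hydroxypyridine in toluene closes the six-membered lactam, which rejoins the route at 32.

Step 22. The catalyst may fail to engage the neopentyl C15 vinyl group intramolecularly, so that oligomerisation or alkene migration overtakes nine-membered ring closure.
- The fallback sets out from 23 and 29 and closes ring E through nitrogen instead of through the alkene.
- Cross-metathesis with excess 29 (same ruthenium catalyst) gives the (E)-alkenyl azido alcohol ketone F6.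
- Diimide (2-nitrobenzenesulfonylhydrazide, Et3N) saturates C17=C18 to the tethered azido alcohol ketone F7.
- BF3·OEt2 followed by aq NaHCO3 triggers the intramolecular azido-Schmidt reaction, which forms rings D and E together in the pentacyclic dienoate lactam F8.
- Hydrogenation under the conditions of step 23 rejoins the route at 34.

Step 14. The primary C8 radical may be reduced by the stannane before the slow seven-membered closure takes place.
- The fallback sets out from 20 and replaces the kinetic radical closure by a reversible anionic one.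
- AgNO2 in ether gives the nitroalkane F9.
- Catalytic DBU brings about the intramolecular nitro-Michael addition to C7, which can only occur on the C11 face, and gives the C8-nitro tetracycle F10.
- Radical denitration (Bu3SnH, AIBN, toluene, reflux) rejoins the route at 21.

Further compounds
F1 | step 21 | C4 trimethylsilyl enol ether of 23 | COC(=O)C1=C2CCC3=C2[C@@]4(C1)C(O[Si](C)(C)C)=C[C@@H](CC3)[C@]4(COC(C)=O)C=C
F2 | step 21 | C6 α-hydroxy ketone | COC(=O)C1=C2CCC3=C2[C@@]4(C1)C(=O)C(O)[C@@H](CC3)[C@]4(COC(C)=O)C=C
F3 | step 21 | C4 methyl ester C6 aldehyde (rings A, B, C) | COC(=O)C1=C2CCC3=C2[C@@](C1)(C(=O)OC)[C@@](COC(C)=O)(C=C)[C@@H](C=O)CC3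
F4 | step 21 | (3R,4R)-5-amino-4-methylpent-1-en-3-ol | C=C[C@@H](O)[C@H](C)CN
F5 | step 21 | amino ester with N5–C6 bond | COC(=O)C1=C2CCC3=C2[C@@](C1)(C(=O)OC)[C@@](COC(C)=O)(C=C)[C@@H](CNC[C@@H](C)[C@H](O)C=C)CC3
F6 | step 22 | (E)-C17=C18 azido alcohol ketone | COC(=O)C1=C2CCC3=C2[C@@]4(C1)C(=O)C[C@@H](CC3)[C@]4(COC(C)=O)/C=C/[C@@H](O)[C@H](C)CN=[N+]=[N-]
F7 | step 22 | tethered azido alcohol ketone (C17–C18 saturated) | COC(=O)C1=C2CCC3=C2[C@@]4(C1)C(=O)C[C@@H](CC3)[C@]4(COC(C)=O)CC[C@@H](O)[C@H](C)CN=[N+]=[N-]
F8 | step 22 | pentacyclic dienoate lactam (ring E saturated) | COC(=O)C1=C2CCC3=C2[C@@]4(C1)C(=O)N5C[C@@H](CC3)[C@]4(COC(C)=O)CC[C@@H](O)[C@H](C)C5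
F9 | step 14 | C8 nitroalkane | COC(=O)C1=C2CCC(CC[N+](=O)[O-])=C2[C@@]3(C1)C(=O)C=C[C@]3(CO[Si](c4ccccc4)(c4ccccc4)C(C)(C)C)C=C
F10 | step 14 | C8-nitro tetracyclic ketone | COC(=O)C1=C2CCC3=C2[C@@]4(C1)C(=O)C[C@@H](C(C3)[N+](=O)[O-])[C@]4(CO[Si](c5ccccc5)(c5ccccc5)C(C)(C)C)C=C
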